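**Assumptions**
- The target is the daucane 5,6-epoxide written in the target SMILES.
- The phenol of the p-hydroxybenzoate is carried as its TBS ether and removed last.
- In the Rh [5+2], the stereocentre at the cleaved cyclopropane carbon is assumed to be transferred with net retention. The Charette ligand enantiomer is the one that gives cyclopropane 5 as drawn (assumed (S,S)).
- Ring positions use azulene numbering: C1 carries OH and iPr, C3a carries Me, C8 carries the ester, and the epoxide is C5–C6. The face bearing the angular CH3 is called β.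

**Retrosynthesis**
1. The target comes from a TBS-protected ester. Late steps are iPrCeCl2 addition to the C1 ketone and V-directed epoxidation of the C5=C6 alkene, syn to the C8–OH.
2. C8–O, C8a–H and C3a–Me derive from a bicyclic enone. Weitz–Scheffer epoxidation followed by SmI2 C–O cleavage installs C8–OH and C8a–H.
3. The key step is a Wender Rh-catalysed [5+2] of a tethered vinylcyclopropane–ynone. It forms the 7-membered ring, the trisubstituted alkene, the quaternary C3a and the 5-ring at once. The stereocentre at the quaternary cyclopropane carbon becomes C3a.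
4. Ring-formation order: the cyclopropane first (Charette), then the 5- and 7-rings together in the [5+2].
5. The vinylcyclopropane comes from methacrolein via a dienol, Charette cyclopropanation, and a three-carbon ynone tether (HWE, Cu–H reduction, Weinreb amide, ethynyl addition).

---

**Step 1**
Reactants: 1 methacrolein; 2 triethyl 2-phosphonopropionate
Product: 3 ethyl (2E)-2,4-dimethylpenta-2,4-dienoate
Conditions: NaH, THF, 0 °C → rt
Reagents that add atoms: none
Why: Horner–Wadsworth–Emmons olefination of an enal with an α-methyl phosphonate gives the E-trisubstituted dienoate.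

**Step 2**
Reactants: 3
Product: 4 (2E)-2,4-dimethylpenta-2,4-dien-1-ol
Conditions: DIBAL-H (2.3 equiv), CH2Cl2, −78 °C
Reagents that add atoms: none
Why: DIBAL-H does a 1,2-reduction of the ester to the allylic alcohol and leaves both alkenes untouched.

**Step 3**
Reactants: 4
Product: 5 [(1R,2S)-1-methyl-2-(prop-1-en-2-yl)cyclopropyl]methanol
Conditions: Et2Zn, CH2I2, (4S,5S)-2-butyl-N,N,N′,N′-tetramethyl-1,3,2-dioxaborolane-4,5-dicarboxamide, CH2Cl2, −10 → 0 °C; basic work-up
Reagents that add atoms: diiodomethane, ICI (supplies the ring CH2)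
Why: Charette's chiral-dioxaborolane Simmons–Smith cyclopropanation is directed by the allylic OH to the proximal E-trisubstituted alkene rather than the isopropenyl group. The ligand sets the quaternary cyclopropane stereocentre (future C3a); the E geometry makes CH2OH and isopropenyl trans.

**Step 4**
Reactants: 5
Product: 6 (1R,2S)-1-methyl-2-(prop-1-en-2-yl)cyclopropane-1-carbaldehyde
Conditions: Dess–Martin periodinane, NaHCO3, CH2Cl2, 0 °C
Reagents that add atoms: none
Why: Buffered DMP oxidation avoids acid-induced cyclopropylcarbinyl ring opening, and the stereocentres are untouched.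

**Step 5**
Reactants: 6; 7 triethyl phosphonoacetate
Product: 8 ethyl (E)-3-[(1S,2S)-1-methyl-2-(prop-1-en-2-yl)cyclopropyl]acrylate
Conditions: NaH, THF, 0 °C → rt
Reagents that add atoms: none
Why: HWE olefination adds the C_b–C_a unit (the enoate carbons that become C2 and C1 of the 5-ring) as the E-enoate.

**Step 6**
Reactants: 8
Product: 9 ethyl 3-[(1R,2S)-1-methyl-2-(prop-1-en-2-yl)cyclopropyl]propanoate
Conditions: [(Ph3P)CuH]6 (5 mol%), PhSiH3 (1.5 equiv), toluene, 0 °C → rt; aq. NH4Cl
Reagents that add atoms: none (delivers H only)
Why: Cu–H conjugate reduction is chemoselective for the enoate. Radical-type reductions such as Mg/MeOH are avoided because they would open the cyclopropylcarbinyl radical.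

**Step 7**
Reactants: 9
Product: 10 N-methoxy-N-methyl-3-[(1R,2S)-1-methyl-2-(prop-1-en-2-yl)cyclopropyl]propanamide
Conditions: MeNH(OMe)·HCl, iPrMgCl (3 equiv), THF, −20 → 0 °C
Reagents that add atoms: N,O-dimethylhydroxylamine hydrochloride, CNOC.Cl
Why: This is the Weinreb amide formation from an ester, giving a ketone precursor that cannot be over-added to.

**Step 8**
Reactants: 10
Product: 11 1-[(1R,2S)-1-methyl-2-(prop-1-en-2-yl)cyclopropyl]pent-4-yn-3-one (the vinylcyclopropane–ynone, drawn with C#CC(=O)CC–cyclopropyl)
Conditions: HC≡CMgBr (2 equiv), THF, 0 °C; cold aq. NH4Cl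
Reagents that add atoms: ethynylmagnesium bromide, C#C[Mg]Br
Why: Weinreb ketone synthesis delivers the terminal ynone, which is the 2π partner and sets the future C1 carbonyl.

**Step 9**
Reactants: 11
Product: 12 (3aR)-3a,6-dimethyl-3,3a,4,7-tetrahydroazulen-1(2H)-one
Conditions: [Rh(CO)2Cl]2 (5 mol%), ClCH2CH2Cl (0.02 M), 80 °C
Reagents that add atoms: none
Why: Proposed new method: an intramolecular Wender-type Rh(I) [5+2] of the vinylcyclopropane with the tethered ynone. Ynone and vinyl coordination, then oxidative cyclisation with cleavage of the proximal C1–C2 cyclopropane bond, gives a rhodacycle. Reductive elimination forms C2–C(alkyne) and vinyl-CH2–C(alkyne) bonds, and the three-atom tether closes the 5-ring while the 7-ring and the trisubstituted C5=C6 alkene (from the isopropenyl group) form. The new quaternary C3a retains the configuration of the cyclopropane carbon, so the stereocentre is transferred. The closest known reaction is the Wender [5+2] forming angular quaternary centres, here extended to an α-methylvinyl group, a quaternary C2 and a terminal ynone.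

**Step 10**
Reactants: 12
Product: 13 8α,8a-epoxy-3a,6-dimethyl-3,3a,4,7-tetrahydroazulen-1(2H)-one (epoxide on the face anti to the angular CH3)
Conditions: 30% H2O2 (5 equiv), 1 M NaOH (1 equiv), MeOH, 0 °C
Reagents that add atoms: hydrogen peroxide, OO
Why: Weitz–Scheffer nucleophilic epoxidation attacks only the enone and leaves the trisubstituted alkene alone. HOO⁻ is expected to add at C8 from the α face, anti to the axial angular methyl, which sets C8 and the epoxide α.

**Step 11**
Reactants: 13
Product: 14 (3aR,8S?,8aS?)-8-hydroxy-3a,6-dimethyl-3,3a,4,7,8,8a-hexahydroazulen-1(2H)-one (8α-OH, trans-fused with 8a-H α and CH3 β; SMILES in list)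
Conditions: SmI2 (2.5 equiv), THF, MeOH (5 equiv), −78 °C
Reagents that add atoms: none (MeOH supplies H only)
Why: Molander's SmI2 reductive cleavage of an α,β-epoxy ketone breaks the α C8a–O bond and keeps the C8–O bond, so C8 is fixed; the Sm(III) enolate is protonated from the α face, anti to the angular methyl, giving trans 8a-H.

**Step 12**
Reactants: 14
Product: 15 5α,6α-epoxy-8α-hydroxy-3a,6-dimethyl-octahydroazulen-1-one (epoxide cis to the C8–OH)
Conditions: VO(acac)2 (5 mol%), TBHP (1.5 equiv, 5.5 M in decane), CH2Cl2, 0 °C
Reagents that add atoms: tert-butyl hydroperoxide, CC(C)(C)OO (one O is transferred)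
Why: V-catalysed hydroxyl-directed (Sharpless–Michaelson) epoxidation of the homoallylic alcohol delivers oxygen syn to the C8–OH, setting C5 and C6; the ketone is inert.

**Step 13**
Reactants: 15; 16 4-(tert-butyldimethylsilyloxy)benzoic acid
Product: 17 8α-[4-(TBSO)benzoyloxy]-5α,6α-epoxy-3a,6-dimethyl-octahydroazulen-1-one
Conditions: 2,4,6-Cl3C6H2COCl, Et3N, THF, rt; then 15 and DMAP, toluene, rt
Reagents that add atoms: none (the acyl group comes from 16)
Why: Yamaguchi esterification acylates the only free OH with retention at C8.

**Step 14**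
Reactants: 17
Product: 18 TBS-protected target (1β-OH, 1α-iPr)
Conditions: iPrMgCl·LiCl (3 equiv), CeCl3 (3 equiv, anhydrous), THF, −78 °C
Reagents that add atoms: isopropylmagnesium chloride–LiCl, CC(C)[Mg]Cl
Why: Organocerium addition to a ketone without enolisation tolerates the aryl ester and epoxide at −78 °C; as for 17-keto steroids, attack is from the α face anti to the angular CH3, giving 1α-iPr and 1β-OH.

**Step 15**
Reactants: 18
Product: 19 target
Conditions: TBAF (1.2 equiv), AcOH (1.2 equiv), THF, 0 °C
Reagents that add atoms: none
Why: Buffered fluoride cleaves the phenolic TBS ether and leaves the ester, epoxide and tertiary alcohol intact.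

---

**Compound list**

| # | Name | SMILES | Role |
|---|---|---|---|
| 1 | methacrolein | C=C(C)C=O | starting material |
| 2 | triethyl 2-phosphonopropionate | CCOC(=O)C(C)P(=O)(OCC)OCC | starting material |
| 3 | ethyl (2E)-2,4-dimethylpenta-2,4-dienoate | CCOC(=O)/C(C)=C/C(C)=C | intermediate |
| 4 | (2E)-2,4-dimethylpenta-2,4-dien-1-ol | OC/C(C)=C/C(C)=C | intermediate |
| 5 | [(1R,2S)-1-methyl-2-(prop-1-en-2-yl)cyclopropyl]methanol | OC[C@]1(C)C[C@H]1C(C)=C | intermediate |
| 6 | (1R,2S)-1-methyl-2-(prop-1-en-2-yl)cyclopropane-1-carbaldehyde | O=C[C@]1(C)C[C@H]1C(C)=C | intermediate |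
| 7 | triethyl phosphonoacetate | CCOC(=O)CP(=O)(OCC)OCC | starting material |
| 8 | ethyl (E)-3-(cyclopropyl)acrylate (cyclopropane as in 5) | CCOC(=O)/C=C/[C@]1(C)C[C@H]1C(C)=C | intermediate |
| 9 | ethyl 3-(cyclopropyl)propanoate | CCOC(=O)CC[C@]1(C)C[C@H]1C(C)=C | intermediate |
| 10 | Weinreb amide of 9 | CON(C)C(=O)CC[C@]1(C)C[C@H]1C(C)=C | intermediate |
| 11 | vinylcyclopropane–ynone | C#CC(=O)CC[C@]1(C)C[C@H]1C(C)=C | intermediate |
| 12 | (3aR)-3a,6-dimethyl-3,3a,4,7-tetrahydroazulen-1(2H)-one | O=C1CC[C@]2(C)CC=C(C)CC=C12 | intermediate |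
| 13 | 8α,8a-epoxy ketone | O=C1CC[C@]2(C)CC=C(C)C[C@@H]3O[C@]123 | intermediate |
| 14 | 8α-hydroxy ketone, trans-fused | O=C1CC[C@]2(C)CC=C(C)C[C@H](O)[C@H]21 | intermediate |
| 15 | 5α,6α-epoxy-8α-hydroxy ketone | O=C1CC[C@]2(C)C[C@@H]3O[C@]3(C)C[C@H](O)[C@H]21 | intermediate |
| 16 | 4-(tert-butyldimethylsilyloxy)benzoic acid | CC(C)(C)[Si](C)(C)Oc1ccc(cc1)C(=O)O | starting material |
| 17 | TBSO-benzoate epoxy ketone | O=C1CC[C@]2(C)C[C@@H]3O[C@]3(C)C[C@H](OC(=O)c3ccc(O[Si](C)(C)C(C)(C)C)cc3)[C@H]21 | intermediate |
| 18 | TBS-protected target | CC(C)[C@]1(O)CC[C@]2(C)C[C@@H]3O[C@]3(C)C[C@H](OC(=O)c3ccc(O[Si](C)(C)C(C)(C)C)cc3)[C@H]21 | intermediate |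
| 19 | target | CC(C)[C@]1(O)CC[C@]2(C)C[C@@H]3O[C@]3(C)C[C@H](OC(=O)c3ccc(O)cc3)[C@H]21 | target |

**Totals:** 15 steps; longest linear sequence 15 (methacrolein → 19); compound 16 is commercial.

**Three steps most likely to fail**

1. **Step 9, Rh [5+2].**
   - Risks: Rh insertion into the more hindered C1–C2 bond to give a tertiary Rh–C, competing C1–C3 cleavage giving a bridged product, the α-methylvinyl group, and the terminal ynone.
   - Fallback: build the 7-ring by a different approach. Use Cu-catalysed asymmetric conjugate addition of an allyl nucleophile to 3-methylcyclopentenone, trap the enolate as an aldol with an aldehyde bearing a methallyl group, then close the ring by RCM. The rest of the route (C8, C8a, epoxide, C1) is unchanged.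

2. **Steps 10–11, facial selectivity at C8 and C8a.**
   - Risk: HOO⁻ could add from the β face, or protonation could give a cis ring fusion.
   - Fallback: use directed chemistry instead. Add iPrCeCl2 1,2 to enone 12, then V-directed epoxidation of the tertiary allylic alcohol. Open the epoxide with Red-Al (hydride at C8a from α), then esterify C8 by Mitsunobu with inversion. This delivers 8α-OAr, 8a-α-H and the correct C1 configuration without relying on enone facial bias.

3. **Step 14, iPrCeCl2 addition late in the route.**
   - Risks: epoxide opening by Lewis-acidic Mg/Ce salts, E1cB loss of the β-aroyloxy group, and epimerisation at C8a.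
   - Fallback: introduce C1 earlier. Protect the C8–OH of 14 as TES, add iPrMgBr/CeCl3, remove TES, then do the V-directed epoxidation and selective secondary-alcohol esterification. Alternatively add isopropenyl-CeCl2 and hydrogenate the 1,1-disubstituted alkene late.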